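The cyclopentane ring (C8–C12, prostaglandin numbering) is made by a formal [3+2] annulation in which an alkoxy donor–acceptor cyclopropane, benzyl 2-oxabicyclo[3.1.0]hexane-6-carboxylate, supplies C9–C8–C12 and the enol silane of acetaldehyde supplies C10–C11; one Lewis-acid operation joins C9 to C10 and C11 to C12. The step exploits the 1,3-dioxygenation at C9 and C11 across the C10 methylene and the carboxyl-level C13 on C12, that is, the gamma-oxy and beta-oxy ester relationships of the ring. The precursor is a cyclopropanated 2,3-dihydrofuran whose tetrahydrofuran ring already carries O9, C7 and C6. Oxidation to the bicyclic lactone and two olefinations then attach both side chains.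

Key step: step 2

Remark: prostaglandin numbering is used for all intermediates; in step 1 the bisoxazoline antipode is the one that delivers the (1R,5R,6R) cyclopropane.

Step 1
Reactants: 1 2,3-dihydrofuran; 2 benzyl diazoacetate
Product: 3 benzyl (1R,5R,6R)-2-oxabicyclo[3.1.0]hexane-6-carboxylate (exo ester)
Conditions: (CuOTf)2·C6H6 (1 mol %), 2,2'-(propane-2,2-diyl)bis[(4S)-4-tert-butyl-4,5-dihydrooxazole] (1.2 mol %), excess 1, CH2Cl2, slow addition of 2, 0 °C to rt
Reagents that add atoms: none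
Why: Copper–bisoxazoline carbene transfer to the electron-rich enol ether (asymmetric cyclopropanation) should give the exo ester, the C2-symmetric ligand choosing the alkene face and thereby setting C8 (and, for the moment, C9 and C12).

Step 2
Reactants: 3 benzyl (1R,5R,6R)-2-oxabicyclo[3.1.0]hexane-6-carboxylate; 4 tert-butyldimethyl(vinyloxy)silane
Product: 7 benzyl (3aR,4R,5R,6aS)-5-[(tert-butyldimethylsilyl)oxy]hexahydro-2H-cyclopenta[b]furan-4-carboxylate, via oxocarbenium silyl ketene acetal 5 (not isolated), via silyloxocarbenium adduct 6 (not isolated)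
Conditions: TMSOTf (0.2 equiv), 4 (3 equiv), CH2Cl2, −78 to −40 °C; Et3N quench
Reagents that add atoms: none
Why: TMSOTf silylates the ester carbonyl and the ring oxygen pushes open the bond between the oxygen-bearing and the ester-bearing cyclopropane carbons of 3, giving the cyclic oxocarbenium ion/silyl ketene acetal 5; the terminal carbon of 4 adds to the oxocarbenium carbon (C9–C10) and the new silyloxocarbenium ion 6 is trapped by the tethered ketene acetal carbon (C11–C12), the trimethylsilyl group returning to triflate. The closest known reaction type is the Lewis-acid-mediated formal [3+2] cycloaddition of 2-alkoxycyclopropanecarboxylates with enol silyl ethers. The cyclopentane closes in a 5-(enolexo)-exo-trig Mukaiyama aldol mode, and only a cis-fused 2-oxabicyclo[3.3.0]octane can form, so C9 follows from the C8 stereocentre of step 1 (attack of 4 on the inside face of the envelope oxocarbenium ion, cis to the C8 side arm). The ester at C12 should take the convex face trans to C7, and the silyloxy group at C11 should end trans to that ester through an antiperiplanar open transition state. The step needs capture of the oxocarbenium ion syn to the arm and ring closure faster than further addition of 4; the intramolecular nucleophile and the reversible ring opening (5 recloses to 3) should secure both.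

Step 3
Reactants: 7 benzyl (3aR,4R,5R,6aS)-5-[(tert-butyldimethylsilyl)oxy]hexahydro-2H-cyclopenta[b]furan-4-carboxylate
Product: 8 (3aR,4R,5R,6aS)-5-[(tert-butyldimethylsilyl)oxy]hexahydro-2H-cyclopenta[b]furan-4-carboxylic acid
Conditions: H2 (1 atm), 10% Pd on carbon, EtOAc, rt
Reagents that add atoms: none
Why: Hydrogenolysis of the benzyl ester frees the acid without touching the silyl ether or the ring ether, and no stereocentre is affected.

Step 4
Reactants: 8 (3aR,4R,5R,6aS)-5-[(tert-butyldimethylsilyl)oxy]hexahydro-2H-cyclopenta[b]furan-4-carboxylic acid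
Product: 9 (3aR,4R,5R,6aS)-5-[(tert-butyldimethylsilyl)oxy]-2-oxohexahydro-2H-cyclopenta[b]furan-4-carboxylic acid
Conditions: RuCl3·xH2O (5 mol %), NaIO4 (4 equiv), CCl4/MeCN/H2O, rt
Reagents that add atoms: sodium periodate [Na+].[O-]I(=O)(=O)=O
Why: RuO4 formed in the flask should oxidise the less hindered methylene next to the ether oxygen (C6) to the lactone carbonyl (ether-to-lactone oxidation), and stereocentres stay as they are.

Step 5
Reactants: 9 (3aR,4R,5R,6aS)-5-[(tert-butyldimethylsilyl)oxy]-2-oxohexahydro-2H-cyclopenta[b]furan-4-carboxylic acid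
Product: 10 (3aR,4S,5R,6aS)-5-[(tert-butyldimethylsilyl)oxy]-4-(hydroxymethyl)hexahydro-2H-cyclopenta[b]furan-2-one
Conditions: BH3·SMe2 (1.5 equiv), THF, 0 °C to rt; aqueous work-up
Reagents that add atoms: none
Why: Borane reduces the carboxylic acid through its acyloxyborane much faster than the lactone (chemoselective borane reduction), giving the primary alcohol at C13.

Step 6
Reactants: 10 (3aR,4S,5R,6aS)-5-[(tert-butyldimethylsilyl)oxy]-4-(hydroxymethyl)hexahydro-2H-cyclopenta[b]furan-2-one
Product: 11 (3aR,4R,5R,6aS)-5-[(tert-butyldimethylsilyl)oxy]-2-oxohexahydro-2H-cyclopenta[b]furan-4-carbaldehyde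
Conditions: Dess–Martin periodinane (1.3 equiv), CH2Cl2, rt
Reagents that add atoms: none
Why: Dess–Martin oxidation gives the aldehyde under non-basic conditions that should avoid epimerisation at C12 and beta-elimination of the C11 silyloxy group.

Step 7
Reactants: 12 (R)-butane-1,3-diol
Product: 13 (R)-4-iodobutan-2-ol
Conditions: I2, PPh3, imidazole, CH2Cl2, 0 °C
Reagents that add atoms: iodine [I][I]
Why: Appel-type iodination with phosphine/iodine is selective for the primary hydroxyl of the 1,3-diol, and the C19 stereocentre comes unchanged from the chiral pool.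

Step 8
Reactants: 13 (R)-4-iodobutan-2-ol
Product: 14 (R)-tert-butyl[(4-iodobutan-2-yl)oxy]dimethylsilane
Conditions: TBSCl, imidazole, DMF, rt
Reagents that add atoms: tert-butyldimethylsilyl chloride CC(C)(C)[Si](C)(C)Cl
Why: Standard silylation protects the secondary alcohol for the strongly basic alkylation that follows.

Step 9
Reactants: 14 (R)-tert-butyl[(4-iodobutan-2-yl)oxy]dimethylsilane; 15 dimethyl (2-oxopropyl)phosphonate
Product: 17 dimethyl [(6R)-6-[(tert-butyldimethylsilyl)oxy]-2-oxoheptyl]phosphonate, via phosphonate dianion 16 (not isolated)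
Conditions: 15, NaH (1.1 equiv), THF, 0 °C; n-BuLi (1.05 equiv), 0 °C; then 14, 0 °C to rt; aqueous work-up
Reagents that add atoms: none
Why: The 1,3-dianion of the beta-keto phosphonate is alkylated by the primary iodide at its more nucleophilic terminal carbon (dianion gamma-alkylation), which assembles C14–C20.

Step 10
Reactants: 11 (3aR,4R,5R,6aS)-5-[(tert-butyldimethylsilyl)oxy]-2-oxohexahydro-2H-cyclopenta[b]furan-4-carbaldehyde; 17 dimethyl [(6R)-6-[(tert-butyldimethylsilyl)oxy]-2-oxoheptyl]phosphonate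
Product: 18 (3aR,4R,5R,6aS)-5-[(tert-butyldimethylsilyl)oxy]-4-[(1E,7R)-7-[(tert-butyldimethylsilyl)oxy]-3-oxooct-1-en-1-yl]hexahydro-2H-cyclopenta[b]furan-2-one
Conditions: LiCl, i-Pr2NEt, MeCN, rt
Reagents that add atoms: none
Why: Horner–Wadsworth–Emmons olefination with the stabilised phosphonate under mild LiCl/amine conditions should give the (E)-enone (C13=C14) without epimerising C12.

Step 11
Reactants: 18 (3aR,4R,5R,6aS)-5-[(tert-butyldimethylsilyl)oxy]-4-[(1E,7R)-7-[(tert-butyldimethylsilyl)oxy]-3-oxooct-1-en-1-yl]hexahydro-2H-cyclopenta[b]furan-2-one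
Product: 19 (3aR,4R,5R,6aS)-5-[(tert-butyldimethylsilyl)oxy]-4-[(1E,3S,7R)-7-[(tert-butyldimethylsilyl)oxy]-3-hydroxyoct-1-en-1-yl]hexahydro-2H-cyclopenta[b]furan-2-one
Conditions: (R)-2-methyl-CBS-oxazaborolidine (0.2 equiv), catecholborane (2 equiv), toluene, −78 °C
Reagents that add atoms: none
Why: Corey–Bakshi–Shibata reduction, in which the oxazaborolidine binds the enone carbonyl with the alkenyl group as the large substituent and directs hydride to one face, should set C15 as S under catalyst control.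

Step 12
Reactants: 19 (3aR,4R,5R,6aS)-5-[(tert-butyldimethylsilyl)oxy]-4-[(1E,3S,7R)-7-[(tert-butyldimethylsilyl)oxy]-3-hydroxyoct-1-en-1-yl]hexahydro-2H-cyclopenta[b]furan-2-one
Product: 20 (3aR,4R,5R,6aS)-5-[(tert-butyldimethylsilyl)oxy]-4-[(1E,3S,7R)-7-[(tert-butyldimethylsilyl)oxy]-3-hydroxyoct-1-en-1-yl]hexahydro-2H-cyclopenta[b]furan-2-ol (lactol, both anomers)
Conditions: i-Bu2AlH (3.5 equiv), CH2Cl2, −78 °C; aq. potassium sodium tartrate
Reagents that add atoms: none
Why: Partial lactone reduction stops at the tetrahedral aluminium hemiacetal at −78 °C and gives the lactol, the extra hydride covering the free C15 hydroxyl.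

Step 13
Reactants: 20 the lactol of step 12; 21 (4-carboxybutyl)triphenylphosphonium bromide
Product: 23 (5Z,9S,11R,13E,15S,19R)-11,19-bis[(tert-butyldimethylsilyl)oxy]-9,15-dihydroxyprosta-5,13-dienoic acid, via carboxylate ylide 22 (not isolated)
Conditions: 21 (5 equiv), KOt-Bu (10 equiv), THF, 0 °C; then 20, 0 °C to rt; aq. citric acid
Reagents that add atoms: none
Why: Wittig olefination of the open hydroxy-aldehyde form of the lactol with the non-stabilised ylide should give the (Z)-alkene C5=C6 under kinetic control.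

Step 14
Reactants: 23 (5Z,9S,11R,13E,15S,19R)-11,19-bis[(tert-butyldimethylsilyl)oxy]-9,15-dihydroxyprosta-5,13-dienoic acid
Product: 24 19(R)-hydroxy prostaglandin F2alpha
Conditions: HF·pyridine, THF/pyridine, 0 °C to rt
Reagents that add atoms: none
Why: Fluoride-mediated desilylation should cleave both secondary silyl ethers without affecting the allylic alcohol, the two alkenes or the acid.

Compound list
1 | 2,3-dihydrofuran | C1=COCC1 | starting material
2 | benzyl diazoacetate | [N-]=[N+]=CC(=O)OCc1ccccc1 | starting material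
3 | benzyl (1R,5R,6R)-2-oxabicyclo[3.1.0]hexane-6-carboxylate | O=C(OCc1ccccc1)[C@@H]1[C@H]2CCO[C@@H]12 | intermediate
4 | tert-butyldimethyl(vinyloxy)silane | C=CO[Si](C)(C)C(C)(C)C | starting material
5 | (3R)-3-[2-(benzyloxy)-2-(trimethylsilyloxy)ethenyl]-4,5-dihydro-3H-furan-1-ium triflate (ring-opened ion pair) | C[Si](C)(C)OC(OCc1ccccc1)=C[C@H]2CC[O+]=C2.[O-]S(=O)(=O)C(F)(F)F | intermediate (not isolated)
6 | adduct of 5 and 4: tetrahydrofuran carrying, cis to each other, the C8 ketene acetal arm and a C9 CH2–CH=O(+)–Si(t-Bu)Me2 arm, as triflate | C[Si](C)(C)OC(OCc1ccccc1)=C[C@H]2CCO[C@H]2CC=[O+][Si](C)(C)C(C)(C)C.[O-]S(=O)(=O)C(F)(F)F | intermediate (not isolated)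
7 | benzyl (3aR,4R,5R,6aS)-5-[(tert-butyldimethylsilyl)oxy]hexahydro-2H-cyclopenta[b]furan-4-carboxylate | O=C(OCc1ccccc1)[C@@H]1[C@H]2CCO[C@H]2C[C@H]1O[Si](C)(C)C(C)(C)C | intermediate
8 | (3aR,4R,5R,6aS)-5-[(tert-butyldimethylsilyl)oxy]hexahydro-2H-cyclopenta[b]furan-4-carboxylic acid | OC(=O)[C@@H]1[C@H]2CCO[C@H]2C[C@H]1O[Si](C)(C)C(C)(C)C | intermediate
9 | (3aR,4R,5R,6aS)-5-[(tert-butyldimethylsilyl)oxy]-2-oxohexahydro-2H-cyclopenta[b]furan-4-carboxylic acid | OC(=O)[C@@H]1[C@H]2CC(=O)O[C@H]2C[C@H]1O[Si](C)(C)C(C)(C)C | intermediate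
10 | (3aR,4S,5R,6aS)-5-[(tert-butyldimethylsilyl)oxy]-4-(hydroxymethyl)hexahydro-2H-cyclopenta[b]furan-2-one | OC[C@@H]1[C@H]2CC(=O)O[C@H]2C[C@H]1O[Si](C)(C)C(C)(C)C | intermediate
11 | (3aR,4R,5R,6aS)-5-[(tert-butyldimethylsilyl)oxy]-2-oxohexahydro-2H-cyclopenta[b]furan-4-carbaldehyde | O=C[C@@H]1[C@H]2CC(=O)O[C@H]2C[C@H]1O[Si](C)(C)C(C)(C)C | intermediate
12 | (R)-butane-1,3-diol | C[C@@H](O)CCO | starting material
13 | (R)-4-iodobutan-2-ol | C[C@@H](O)CCI | intermediate
14 | (R)-tert-butyl[(4-iodobutan-2-yl)oxy]dimethylsilane | C[C@@H](O[Si](C)(C)C(C)(C)C)CCI | intermediate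
15 | dimethyl (2-oxopropyl)phosphonate | CC(=O)CP(=O)(OC)OC | starting material
16 | sodium lithium 1,3-dianion of dimethyl (2-oxopropyl)phosphonate | [Na+].[Li+].[CH2-]C(=O)[CH-]P(=O)(OC)OC | intermediate (not isolated)
17 | dimethyl [(6R)-6-[(tert-butyldimethylsilyl)oxy]-2-oxoheptyl]phosphonate | C[C@@H](O[Si](C)(C)C(C)(C)C)CCCC(=O)CP(=O)(OC)OC | intermediate
18 | (3aR,4R,5R,6aS)-5-[(tert-butyldimethylsilyl)oxy]-4-[(1E,7R)-7-[(tert-butyldimethylsilyl)oxy]-3-oxooct-1-en-1-yl]hexahydro-2H-cyclopenta[b]furan-2-one | C[C@@H](O[Si](C)(C)C(C)(C)C)CCCC(=O)/C=C/[C@@H]1[C@H]2CC(=O)O[C@H]2C[C@H]1O[Si](C)(C)C(C)(C)C | intermediate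
19 | (3aR,4R,5R,6aS)-5-[(tert-butyldimethylsilyl)oxy]-4-[(1E,3S,7R)-7-[(tert-butyldimethylsilyl)oxy]-3-hydroxyoct-1-en-1-yl]hexahydro-2H-cyclopenta[b]furan-2-one | C[C@@H](O[Si](C)(C)C(C)(C)C)CCC[C@H](O)/C=C/[C@@H]1[C@H]2CC(=O)O[C@H]2C[C@H]1O[Si](C)(C)C(C)(C)C | intermediate
20 | (3aR,4R,5R,6aS)-5-[(tert-butyldimethylsilyl)oxy]-4-[(1E,3S,7R)-7-[(tert-butyldimethylsilyl)oxy]-3-hydroxyoct-1-en-1-yl]hexahydro-2H-cyclopenta[b]furan-2-ol (both anomers) | C[C@@H](O[Si](C)(C)C(C)(C)C)CCC[C@H](O)/C=C/[C@@H]1[C@H]2CC(O)O[C@H]2C[C@H]1O[Si](C)(C)C(C)(C)C | intermediate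
21 | (4-carboxybutyl)triphenylphosphonium bromide | OC(=O)CCCC[P+](c1ccccc1)(c1ccccc1)c1ccccc1.[Br-] | starting material
22 | potassium 5-(triphenyl-lambda5-phosphanylidene)pentanoate (ylide) | [K+].[O-]C(=O)CCCC=P(c1ccccc1)(c1ccccc1)c1ccccc1 | intermediate (not isolated)
23 | (5Z,9S,11R,13E,15S,19R)-11,19-bis[(tert-butyldimethylsilyl)oxy]-9,15-dihydroxyprosta-5,13-dienoic acid | C[C@@H](O[Si](C)(C)C(C)(C)C)CCC[C@H](O)/C=C/[C@@H]1[C@@H](C/C=C\CCCC(=O)O)[C@@H](O)C[C@H]1O[Si](C)(C)C(C)(C)C | intermediate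
24 | 19(R)-hydroxy prostaglandin F2alpha | C[C@@H](O)CCC[C@H](O)/C=C/[C@@H]1[C@@H](C/C=C\CCCC(=O)O)[C@@H](O)C[C@H]1O | target

Total step count: 14. Longest linear sequence: 11 steps (steps 1 to 6 and 10 to 14, from 2,3-dihydrofuran).

Steps most likely to fail

Step 2 (key step). The oxocarbenium ion of 5 may be captured by 4 on the face anti to the ketene acetal arm, which gives an adduct that cannot close to the cis-fused bicycle. The silyloxocarbenium ion 6 may also add further 4 instead of cyclising, or the closure may show poor facial control at C11. The fallback sets out from 3 and changes the two-carbon partner to the ketene silyl acetal of methyl acetate, tert-butyl[(1-methoxyethenyl)oxy]dimethylsilane (TiCl4, CH2Cl2, −78 °C). This non-oligomerising partner should give the mixed ketal benzyl (3aR,4R,6aS)-5-methoxy-5-[(tert-butyldimethylsilyl)oxy]hexahydro-2H-cyclopenta[b]furan-4-carboxylate F1, which acidic work-up hydrolyses to the beta-keto ester benzyl (3aR,4R,6aS)-5-oxohexahydro-2H-cyclopenta[b]furan-4-carboxylate F2. In F2 the C12 centre equilibrates to the convex face. NaBH4 in MeOH at low temperature should then deliver hydride to the C11 ketone from the convex face and give benzyl (3aR,4R,5R,6aS)-5-hydroxyhexahydro-2H-cyclopenta[b]furan-4-carboxylate F3. Silylation with TBSOTf and 2,6-lutidine comes back to the route at 7.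

Step 4. RuO4 may attack the ring-fusion C9–H (ring cleavage to a keto acid) or over-oxidise the substrate. The fallback sets out from 7 and replaces the C–H oxidation by ether cleavage and stepwise oxidation. Me2BBr in CH2Cl2 at low temperature should open the tetrahydrofuran at the primary carbon to give benzyl (1R,2R,3S,5R)-2-(2-bromoethyl)-3-hydroxy-5-[(tert-butyldimethylsilyl)oxy]cyclopentane-1-carboxylate F4. Kornblum-type oxidation of the bromide (N-methylmorpholine N-oxide, DMSO) should give the aldehyde, which closes to the lactol benzyl (3aR,4R,5R,6aS)-5-[(tert-butyldimethylsilyl)oxy]-2-hydroxyhexahydro-2H-cyclopenta[b]furan-4-carboxylate F5. TEMPO with PhI(OAc)2 should oxidise it to the lactone benzyl (3aR,4R,5R,6aS)-5-[(tert-butyldimethylsilyl)oxy]-2-oxohexahydro-2H-cyclopenta[b]furan-4-carboxylate F6. Hydrogenolysis (H2, Pd on carbon) comes back to the route at 9.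

Step 1. The carbene transfer may proceed with insufficient enantiofacial discrimination or exo selectivity. The fallback sets out from 1 and 2 and separates ring formation from enantiocontrol. Rh2(OAc)4-catalysed cyclopropanation should give the racemic exo ester, that is 3 together with its mirror image benzyl (1S,5S,6S)-2-oxabicyclo[3.1.0]hexane-6-carboxylate F7. An esterase or lipase selected to hydrolyse F7 (kinetic resolution, phosphate buffer) should convert it into (1S,5S,6S)-2-oxabicyclo[3.1.0]hexane-6-carboxylic acid F8, which is removed by basic extraction. The unreacted ester comes back to the route at 3.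

Further compounds
F1 | step 2 | benzyl (3aR,4R,6aS)-5-methoxy-5-[(tert-butyldimethylsilyl)oxy]hexahydro-2H-cyclopenta[b]furan-4-carboxylate | O=C(OCc1ccccc1)[C@@H]1[C@H]2CCO[C@H]2CC1(OC)O[Si](C)(C)C(C)(C)C
F2 | step 2 | benzyl (3aR,4R,6aS)-5-oxohexahydro-2H-cyclopenta[b]furan-4-carboxylate | O=C(OCc1ccccc1)[C@@H]1[C@H]2CCO[C@H]2CC1=O
F3 | step 2 | benzyl (3aR,4R,5R,6aS)-5-hydroxyhexahydro-2H-cyclopenta[b]furan-4-carboxylate | O=C(OCc1ccccc1)[C@@H]1[C@H]2CCO[C@H]2C[C@H]1O
F4 | step 4 | benzyl (1R,2R,3S,5R)-2-(2-bromoethyl)-3-hydroxy-5-[(tert-butyldimethylsilyl)oxy]cyclopentane-1-carboxylate | O=C(OCc1ccccc1)[C@@H]1[C@@H](CCBr)[C@@H](O)C[C@H]1O[Si](C)(C)C(C)(C)C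
F5 | step 4 | benzyl (3aR,4R,5R,6aS)-5-[(tert-butyldimethylsilyl)oxy]-2-hydroxyhexahydro-2H-cyclopenta[b]furan-4-carboxylate | O=C(OCc1ccccc1)[C@@H]1[C@H]2CC(O)O[C@H]2C[C@H]1O[Si](C)(C)C(C)(C)C
F6 | step 4 | benzyl (3aR,4R,5R,6aS)-5-[(tert-butyldimethylsilyl)oxy]-2-oxohexahydro-2H-cyclopenta[b]furan-4-carboxylate | O=C(OCc1ccccc1)[C@@H]1[C@H]2CC(=O)O[C@H]2C[C@H]1O[Si](C)(C)C(C)(C)C
F7 | step 1 | benzyl (1S,5S,6S)-2-oxabicyclo[3.1.0]hexane-6-carboxylate | O=C(OCc1ccccc1)[C@H]1[C@@H]2CCO[C@H]12
F8 | step 1 | (1S,5S,6S)-2-oxabicyclo[3.1.0]hexane-6-carboxylic acid | OC(=O)[C@H]1[C@@H]2CCO[C@H]12
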